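**Retrosynthetic overview**

1. The strategy rests on the trans-vicinal benzyl groups at C3 (α) and C4 (β) of the γ-butyrolactone. Both benzylic C–C bonds are made in one pot across the C3=C4 bond of (5R)-5-(l-menthyloxy)-2(5H)-furanone 4, from the lithiated ring A dithiane 36 (at C4) and the ring B benzylic bromide 20 (at C3). The acetal carbon C5 relays its configuration to C4 and C3 and is later reduced to the lactone CH2.
2. Ring A dithiane 35: the dihydrofuran ring is closed by Mitsunobu etherification (O–C2 bond, inversion) of an anti 1,2-diaryl-1,3-diol. The diol comes from an auxiliary-controlled anti-aldol of an arylacetyl imide (from 5-bromo-2-hydroxy-3-methoxybenzaldehyde 5) with O-benzylvanillin 12, followed by Br → CHO → dithiane.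
3. Ring B bromide 20: the mirror-image anti-aldol from the same two aldehydes, with the diol held open as an acetonide, then Br → CH2OH → CH2Br.
4. Ring order: butenolide (from the furan of furfural, step 1), 1,3-dioxane protecting ring (step 9), dihydrobenzofuran (step 20), dithiane (step 22, temporary), lactone re-closed after acetal hydrolysis and reduction (step 25). The endgame is desulfurisation, acetal reduction, acid deprotection and hydrogenolysis.

Key step: step 23

**Remarks**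

- Assumption: the MgCl2-catalysed anti-aldol of the arylacetyl imides is taken to follow the facial sense of propionyl imides (attack on the chelated Z-enolate opposite the 4-benzyl group). If the opposite sense held, auxiliaries 9 and 24 would be exchanged between the two series.
- Compounds 1, 3, 5, 9, 12 and 24 are taken as commercial.
- Shorthand: ArA = (2S,3R)-2-[4-(benzyloxy)-3-methoxyphenyl]-3-[(tert-butyldimethylsilyloxy)methyl]-7-methoxy-2,3-dihydrobenzofuran-5-yl.
- Shorthand: ArB = 4-(benzyloxy)-3-[(4S,5S)-4-(4-benzyloxy-3-methoxyphenyl)-2,2-dimethyl-1,3-dioxan-5-yl]-5-methoxyphenyl.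

**Route**

*Butenolide acceptor*

Step 1
Reactants: 1 furfural
Product: 2 5-hydroxy-2(5H)-furanone (racemic lactol)
Conditions: O2, hν (visible), rose bengal disodium salt (C20H2Cl4I4Na2O5, cat.), MeOH, rt
Reagents that add atoms: dioxygen O=O
Why: Sensitised singlet-oxygen [4+2] cycloaddition to the furan gives an endoperoxide whose methanol hemiacetal fragments with loss of methyl formate to the hydroxybutenolide (furfural photooxygenation); the lactol carbon is formed racemic.

Step 2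
Reactants: 2 5-hydroxy-2(5H)-furanone; 3 (−)-menthol
Product: 4 (5R)-5-(l-menthyloxy)-2(5H)-furanone
Conditions: CSA (cat.), toluene, reflux, Dean–Stark; crystallisation from petroleum ether, −20 °C; mother liquor re-equilibrated with CSA
Reagents that add atoms: none
Why: Acid-catalysed acetalisation of the lactol gives both C5 epimers, which interconvert under the acid, and the C5 stereocentre is set by selective crystallisation of the (5R) menthyl acetal with recycling of the mother liquor.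

*Ring B benzylic bromide*

Step 3
Reactants: 5 5-bromo-2-hydroxy-3-methoxybenzaldehyde
Product: 6 2-(benzyloxy)-5-bromo-3-methoxybenzaldehyde
Conditions: BnBr, K2CO3, DMF, rt
Reagents that add atoms: benzyl bromide BrCc1ccccc1
Why: Williamson etherification of the phenoxide installs a benzyl ether that survives every later step and leaves with the other benzyl ethers in the last step.

Step 4
Reactants: 6 2-(benzyloxy)-5-bromo-3-methoxybenzaldehyde
Product: 7 2-[2-(benzyloxy)-5-bromo-3-methoxyphenyl]acetonitrile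
Conditions: TosMIC, KOt-Bu, DME, −40 °C; then MeOH, reflux
Reagents that add atoms: p-toluenesulfonylmethyl isocyanide Cc1ccc(cc1)S(=O)(=O)C[N+]#[C-]
Why: van Leusen reductive cyanation, in which the TosMIC anion adds to the aldehyde and methanolysis of the oxazoline intermediate expels formate and sulfinate, gives the one-carbon homologated nitrile without touching the aryl bromide.

Step 5
Reactants: 7 2-[2-(benzyloxy)-5-bromo-3-methoxyphenyl]acetonitrile
Product: 8 2-[2-(benzyloxy)-5-bromo-3-methoxyphenyl]acetic acid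
Conditions: NaOH, EtOH/H2O, reflux; then aq. HCl
Reagents that add atoms: sodium hydroxide [Na+].[OH-]; water O
Why: Alkaline nitrile hydrolysis followed by acidification gives the arylacetic acid, the aryl bromide and benzyl ether being inert to aqueous hydroxide.

Step 6
Reactants: 8 2-[2-(benzyloxy)-5-bromo-3-methoxyphenyl]acetic acid; 9 (S)-4-benzyl-2-oxazolidinone
Product: 11 (S)-4-benzyl-3-{2-[2-(benzyloxy)-5-bromo-3-methoxyphenyl]acetyl}oxazolidin-2-one, via mixed pivalic anhydride 10 (not isolated)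
Conditions: PivCl, Et3N, THF, −20 °C; then 9, LiCl, −20 °C → rt
Reagents that add atoms: none
Why: N-Acylation of the oxazolidinone through the mixed pivalic anhydride works because the hindered pivaloyl carbonyl directs attack to the arylacetyl carbonyl.

Step 7
Reactants: 11 (S)-4-benzyl-3-{2-[2-(benzyloxy)-5-bromo-3-methoxyphenyl]acetyl}oxazolidin-2-one; 12 4-(benzyloxy)-3-methoxybenzaldehyde
Product: 13 (S)-4-benzyl-3-{(2R,3S)-2-[2-(benzyloxy)-5-bromo-3-methoxyphenyl]-3-[4-(benzyloxy)-3-methoxyphenyl]-3-(trimethylsilyloxy)propanoyl}oxazolidin-2-one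
Conditions: MgCl2 (20 mol %), Et3N, TMSCl, EtOAc, rt
Reagents that add atoms: chlorotrimethylsilane C[Si](C)(C)Cl
Why: In this MgCl2-catalysed direct anti-aldol of an N-acyloxazolidinone with a non-enolisable aromatic aldehyde (Evans anti-aldol), the chelated Z magnesium enolate is attacked opposite the 4-benzyl group to set C2 (R), the boat-like transition state sets C3 (S) anti, and silylation of the aldolate turns the metal over and blocks retro-aldol.

Step 8
Reactants: 13 anti-aldol trimethylsilyl ether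
Product: 15 (1S,2S)-2-[2-(benzyloxy)-5-bromo-3-methoxyphenyl]-1-[4-(benzyloxy)-3-methoxyphenyl]propane-1,3-diol, via silyl ether alcohol 14 (not isolated)
Conditions: LiBH4, MeOH (1 equiv), THF, 0 °C; then K2CO3, MeOH, rt
Reagents that add atoms: none
Why: LiBH4 reduces the imide carbonyl to the primary alcohol and releases the auxiliary while the silylated β-oxygen prevents retro-aldol and C2 epimerisation, and mild methanolysis then removes the TMS group.

Step 9
Reactants: 15 (1S,2S)-diol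
Product: 16 (4S,5S)-5-[2-(benzyloxy)-5-bromo-3-methoxyphenyl]-4-[4-(benzyloxy)-3-methoxyphenyl]-2,2-dimethyl-1,3-dioxane (ArB–Br)
Conditions: 2,2-dimethoxypropane, PPTS (cat.), CH2Cl2, rt
Reagents that add atoms: 2,2-dimethoxypropane COC(C)(C)OC
Why: Acid-catalysed transacetalisation gives the 1,3-dioxane with both aryl groups equatorial, a base-stable mask for the diol during the organolithium and enolate steps.

Step 10
Reactants: 16 ArB–Br
Product: 19 ArB–CH2OH {4-(benzyloxy)-3-[(4S,5S)-4-(4-benzyloxy-3-methoxyphenyl)-2,2-dimethyl-1,3-dioxan-5-yl]-5-methoxyphenyl}methanol, via aryllithium 17 (not isolated), via aldehyde 18 (not isolated)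
Conditions: n-BuLi, THF, −78 °C; DMF, −78 → 0 °C; then MeOH, NaBH4, 0 °C
Reagents that add atoms: N,N-dimethylformamide CN(C)C=O
Why: Bromine–lithium exchange at −78 °C outruns any deprotonation, the aryllithium is formylated by DMF (Bouveault formylation), and the aldehyde released on adding methanol is reduced in the same flask by NaBH4.

Step 11
Reactants: 19 ArB–CH2OH
Product: 20 ArB–CH2Br (4S,5S)-5-[2-(benzyloxy)-5-(bromomethyl)-3-methoxyphenyl]-4-[4-(benzyloxy)-3-methoxyphenyl]-2,2-dimethyl-1,3-dioxane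
Conditions: CBr4, PPh3, CH2Cl2, 0 °C; used at once
Reagents that add atoms: carbon tetrabromide BrC(Br)(Br)Br
Why: Appel bromination converts the electron-rich benzylic alcohol to the bromide under neutral conditions that leave the acetonide intact.

*Ring A dithiane*

Step 12
Reactants: 5 5-bromo-2-hydroxy-3-methoxybenzaldehyde
Product: 21 2-(allyloxy)-5-bromo-3-methoxybenzaldehyde
Conditions: allyl bromide, K2CO3, DMF, rt
Reagents that add atoms: allyl bromide C=CCBr
Why: Williamson etherification gives an allyl ether that withstands the base and hydride steps and can later be removed in the presence of the benzyl ether, the silyl ether and the aryl bromide.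

Step 13
Reactants: 21 2-(allyloxy)-5-bromo-3-methoxybenzaldehyde
Product: 22 2-[2-(allyloxy)-5-bromo-3-methoxyphenyl]acetonitrile
Conditions: TosMIC, KOt-Bu, DME, −40 °C; then MeOH, reflux
Reagents that add atoms: p-toluenesulfonylmethyl isocyanide Cc1ccc(cc1)S(=O)(=O)C[N+]#[C-]
Why: van Leusen reductive cyanation homologates the aldehyde to the arylacetonitrile as in step 4.

Step 14
Reactants: 22 2-[2-(allyloxy)-5-bromo-3-methoxyphenyl]acetonitrile
Product: 23 2-[2-(allyloxy)-5-bromo-3-methoxyphenyl]acetic acid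
Conditions: NaOH, EtOH/H2O, reflux; then aq. HCl
Reagents that add atoms: sodium hydroxide [Na+].[OH-]; water O
Why: Alkaline nitrile hydrolysis as in step 5, the allyl ether being stable to aqueous hydroxide.

Step 15
Reactants: 23 2-[2-(allyloxy)-5-bromo-3-methoxyphenyl]acetic acid; 24 (R)-4-benzyl-2-oxazolidinone
Product: 26 (R)-4-benzyl-3-{2-[2-(allyloxy)-5-bromo-3-methoxyphenyl]acetyl}oxazolidin-2-one, via mixed pivalic anhydride 25 (not isolated)
Conditions: PivCl, Et3N, THF, −20 °C; then 24, LiCl, −20 °C → rt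
Reagents that add atoms: none
Why: Mixed-anhydride N-acylation as in step 6, here with the enantiomeric auxiliary.

Step 16
Reactants: 26 (R)-4-benzyl-3-{2-[2-(allyloxy)-5-bromo-3-methoxyphenyl]acetyl}oxazolidin-2-one; 12 4-(benzyloxy)-3-methoxybenzaldehyde
Product: 27 (R)-4-benzyl-3-{(2S,3R)-2-[2-(allyloxy)-5-bromo-3-methoxyphenyl]-3-[4-(benzyloxy)-3-methoxyphenyl]-3-(trimethylsilyloxy)propanoyl}oxazolidin-2-one
Conditions: MgCl2 (20 mol %), Et3N, TMSCl, EtOAc, rt
Reagents that add atoms: chlorotrimethylsilane C[Si](C)(C)Cl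
Why: The same MgCl2-catalysed Evans anti-aldol as step 7 with the (R)-auxiliary gives the mirror-image stereodiad, C2 (S) set by attack opposite the 4-benzyl group and C3 (R) by the anti-selective transition state.

Step 17
Reactants: 27 anti-aldol trimethylsilyl ether
Product: 29 (1R,2R)-2-[2-(allyloxy)-5-bromo-3-methoxyphenyl]-1-[4-(benzyloxy)-3-methoxyphenyl]propane-1,3-diol, via silyl ether alcohol 28 (not isolated)
Conditions: LiBH4, MeOH (1 equiv), THF, 0 °C; then K2CO3, MeOH, rt
Reagents that add atoms: none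
Why: Reductive removal of the auxiliary with LiBH4 and methanolysis of the TMS ether as in step 8, without loss of either stereocentre.

Step 18
Reactants: 29 (1R,2R)-diol
Product: 30 (1R,2R)-2-[2-(allyloxy)-5-bromo-3-methoxyphenyl]-1-[4-(benzyloxy)-3-methoxyphenyl]-3-(tert-butyldimethylsilyloxy)propan-1-ol
Conditions: TBSCl (1.05 equiv), imidazole, CH2Cl2, 0 °C
Reagents that add atoms: tert-butyldimethylsilyl chloride CC(C)(C)[Si](C)(C)Cl
Why: The primary hydroxyl is silylated far faster than the hindered secondary benzylic one, which blocks the competing ring closure onto the primary carbon in step 20.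

Step 19
Reactants: 30 primary silyl ether
Product: 31 (1R,2R)-2-(5-bromo-2-hydroxy-3-methoxyphenyl)-1-[4-(benzyloxy)-3-methoxyphenyl]-3-(tert-butyldimethylsilyloxy)propan-1-ol
Conditions: Pd(PPh3)4 (5 mol %), morpholine, THF, rt
Reagents that add atoms: none
Why: Zerovalent palladium ionises the aryl allyl ether to a π-allyl complex that morpholine captures (Tsuji–Trost deallylation), a process much faster at rt than oxidative addition into the electron-rich aryl bromide.

Step 20
Reactants: 31 phenol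
Product: 32 ArA–Br (2S,3R)-2-[4-(benzyloxy)-3-methoxyphenyl]-5-bromo-3-[(tert-butyldimethylsilyloxy)methyl]-7-methoxy-2,3-dihydrobenzofuran
Conditions: PPh3, DIAD, THF, 0 °C → rt
Reagents that add atoms: none
Why: Intramolecular Mitsunobu etherification, in which the oxyphosphonium of the benzylic carbinol is displaced by the ortho phenoxide in a 5-exo-tet SN2 closure, inverts the (1R) carbinol to C2 (S) and so gives the trans ring with C3 (R) unchanged.

Step 21
Reactants: 32 ArA–Br
Product: 34 ArA–CHO (2S,3R)-2-[4-(benzyloxy)-3-methoxyphenyl]-3-[(tert-butyldimethylsilyloxy)methyl]-7-methoxy-2,3-dihydrobenzofuran-5-carbaldehyde, via aryllithium 33 (not isolated)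
Conditions: n-BuLi, THF, −78 °C; DMF, −78 → 0 °C; H2O
Reagents that add atoms: N,N-dimethylformamide CN(C)C=O
Why: Bromine–lithium exchange followed by Bouveault formylation with DMF is compatible with the silyl ether, the benzyl ether and the cyclic benzylic ether at −78 °C.

Step 22
Reactants: 34 ArA–CHO
Product: 35 2-ArA-1,3-dithiane
Conditions: HS(CH2)3SH, I2 (10 mol %), CH2Cl2, rt
Reagents that add atoms: propane-1,3-dithiol SCCCS
Why: Iodine-catalysed dithioacetalisation of the aromatic aldehyde is mild enough to spare the primary TBS ether and the acid-sensitive benzylic C2–O bond.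

*Key coupling and endgame*

Step 23
Reactants: 35 2-ArA-1,3-dithiane; 4 (5R)-5-(l-menthyloxy)-2(5H)-furanone; 20 ArB–CH2Br
Product: 38 (3R,4R,5R)-3-(ArB-methyl)-4-(2-ArA-1,3-dithian-2-yl)-5-(l-menthyloxy)dihydrofuran-2(3H)-one, via lithiated dithiane 36 (not isolated), via lithium enolate 37 (not isolated)
Conditions: n-BuLi, THF, −30 → 0 °C; 4, −78 °C; then 20, DMPU, −78 → −20 °C
Reagents that add atoms: none
Why: n-BuLi removes the C2 proton of dithiane 35, and the soft sulfur-stabilised benzylic carbanion 36 adds in Michael fashion to C4 of butenolide 4 to give lithium enolate 37, which DMPU loosens for SN2 C-benzylation at C3 by the activated benzylic bromide 20. The closest known reaction type is the one-pot conjugate addition of lithiated 2-aryl-1,3-dithianes to 5-alkoxy-2(5H)-furanones with trapping of the enolate by benzylic bromides, as used for trans-dibenzylbutyrolactone lignans. No ring is closed; the C4–C(dithiane) and C3–CH2 bonds are formed. The new C4 stereocentre (R) is set by the C5 acetal because the nucleophile enters anti to the menthyloxy group, and the new C3 stereocentre (R) is set by C4 because the bromide enters anti to the bulky dithianyl group, so the 3,4-trans-4,5-trans lactone should result. The step needs 1,4- over 1,2-addition, which the soft hindered anion and −78 °C secure, and C-alkylation before proton transfer, which the reactive 4-alkoxybenzylic bromide and the absence of a more acidic C–H in 37 secure; 36 must be consumed by 4 before 20 is added so that it is not benzylated directly.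

Step 24
Reactants: 38 dithianyl lactone
Product: 39 (3R,4R,5R)-3-(ArB-methyl)-4-(ArA-methyl)-5-(l-menthyloxy)dihydrofuran-2(3H)-one
Conditions: NiCl2·6H2O, NaBH4, THF/MeOH, 0 °C
Reagents that add atoms: none
Why: Nickel boride generated in the flask cleaves both benzylic C–S bonds reductively (dithioacetal desulfurisation) and is expected to spare benzyl ethers, the acetonide, the silyl ether and the acetal lactone.

Step 25
Reactants: 39 menthyloxy lactone
Product: 41 (3R,4R)-3-(ArB-methyl)-4-(ArA-methyl)dihydrofuran-2(3H)-one, via potassium hydroxy carboxylate 40 (not isolated)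
Conditions: KOH, NaBH4, EtOH/THF/H2O, rt; then 1 M HCl to pH 3, rt
Reagents that add atoms: none
Why: Hydroxide opens the acylal to the carboxylate and the aldehyde with loss of menthol, NaBH4 reduces the aldehyde as it forms so that C4 has little chance to epimerise, and acidification relactonises the γ-hydroxy acid with C3 and C4 unchanged.

Step 26
Reactants: 41 protected lactone
Product: 42 (3R,4R)-3-{4-(benzyloxy)-3-[(1S,2S)-1-(4-benzyloxy-3-methoxyphenyl)-1,3-dihydroxypropan-2-yl]-5-methoxybenzyl}-4-{[(2S,3R)-2-(4-benzyloxy-3-methoxyphenyl)-3-(hydroxymethyl)-7-methoxy-2,3-dihydrobenzofuran-5-yl]methyl}dihydrofuran-2(3H)-one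
Conditions: AcOH/THF/H2O (3:1:1), 45 °C
Reagents that add atoms: none
Why: Mild aqueous acid hydrolyses the isopropylidene acetal and the primary TBS ether while all three phenols are still benzylated, so the benzylic carbinol cannot be captured by an ortho phenol and is not ionised by so weak an acid.

Step 27
Reactants: 42 tri-O-benzyl triol
Product: 43 target, (3R,4R)-3-{4-hydroxy-3-[(1S,2S)-1,3-dihydroxy-1-(4-hydroxy-3-methoxyphenyl)propan-2-yl]-5-methoxybenzyl}-4-{[(2S,3R)-2-(4-hydroxy-3-methoxyphenyl)-3-(hydroxymethyl)-7-methoxy-2,3-dihydrobenzofuran-5-yl]methyl}dihydrofuran-2(3H)-one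
Conditions: H2 (1 atm), 10% Pd/C, EtOAc/EtOH, rt
Reagents that add atoms: none
Why: Neutral catalytic hydrogenolysis removes the three aryl benzyl ethers much faster than it cleaves the secondary benzylic alcohol or the dihydrobenzofuran C2–O bond, so the reaction is stopped once debenzylation is complete.

**Compound list**

1 | furfural | O=Cc1ccco1 | starting material
2 | 5-hydroxy-2(5H)-furanone (racemic) | OC1OC(=O)C=C1 | intermediate
3 | (−)-menthol, (1R,2S,5R)-2-isopropyl-5-methylcyclohexanol | CC(C)[C@@H]1CC[C@@H](C)C[C@H]1O | starting material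
4 | (5R)-5-(l-menthyloxy)-2(5H)-furanone | CC(C)[C@@H]1CC[C@@H](C)C[C@H]1O[C@H]1C=CC(=O)O1 | intermediate
5 | 5-bromo-2-hydroxy-3-methoxybenzaldehyde | COc1cc(Br)cc(C=O)c1O | starting material
6 | 2-(benzyloxy)-5-bromo-3-methoxybenzaldehyde | COc1cc(Br)cc(C=O)c1OCc1ccccc1 | intermediate
7 | 2-[2-(benzyloxy)-5-bromo-3-methoxyphenyl]acetonitrile | COc1cc(Br)cc(CC#N)c1OCc1ccccc1 | intermediate
8 | 2-[2-(benzyloxy)-5-bromo-3-methoxyphenyl]acetic acid | COc1cc(Br)cc(CC(=O)O)c1OCc1ccccc1 | intermediate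
9 | (S)-4-benzyl-2-oxazolidinone | O=C1OC[C@H](Cc2ccccc2)N1 | starting material
10 | mixed anhydride of 8 with pivalic acid | COc1cc(Br)cc(CC(=O)OC(=O)C(C)(C)C)c1OCc1ccccc1 | intermediate
11 | (S)-4-benzyl-3-{2-[2-(benzyloxy)-5-bromo-3-methoxyphenyl]acetyl}oxazolidin-2-one | COc1cc(Br)cc(CC(=O)N2[C@@H](Cc3ccccc3)COC2=O)c1OCc1ccccc1 | intermediate
12 | 4-(benzyloxy)-3-methoxybenzaldehyde (O-benzylvanillin) | COc1cc(C=O)ccc1OCc1ccccc1 | starting material
13 | (S)-4-benzyl-3-{(2R,3S)-2-[2-(benzyloxy)-5-bromo-3-methoxyphenyl]-3-[4-(benzyloxy)-3-methoxyphenyl]-3-(trimethylsilyloxy)propanoyl}oxazolidin-2-one | COc1cc(ccc1OCc1ccccc1)[C@@H](O[Si](C)(C)C)[C@H](C(=O)N1[C@@H](Cc2ccccc2)COC1=O)c1cc(Br)cc(OC)c1OCc1ccccc1 | intermediate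
14 | (2S,3S)-2-[2-(benzyloxy)-5-bromo-3-methoxyphenyl]-3-[4-(benzyloxy)-3-methoxyphenyl]-3-(trimethylsilyloxy)propan-1-ol | COc1cc(ccc1OCc1ccccc1)[C@@H](O[Si](C)(C)C)[C@H](CO)c1cc(Br)cc(OC)c1OCc1ccccc1 | intermediate
15 | (1S,2S)-2-[2-(benzyloxy)-5-bromo-3-methoxyphenyl]-1-[4-(benzyloxy)-3-methoxyphenyl]propane-1,3-diol | COc1cc(ccc1OCc1ccccc1)[C@@H](O)[C@H](CO)c1cc(Br)cc(OC)c1OCc1ccccc1 | intermediate
16 | ArB–Br, (4S,5S)-5-[2-(benzyloxy)-5-bromo-3-methoxyphenyl]-4-[4-(benzyloxy)-3-methoxyphenyl]-2,2-dimethyl-1,3-dioxane | COc1cc([C@@H](OC(C)(C)OC2)[C@H]2c2cc(Br)cc(OC)c2OCc2ccccc2)ccc1OCc1ccccc1 | intermediate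
17 | ArB–Li, aryllithium from 16 | COc1cc([C@@H](OC(C)(C)OC2)[C@H]2c2cc([Li])cc(OC)c2OCc2ccccc2)ccc1OCc1ccccc1 | intermediate
18 | ArB–CHO, 4-(benzyloxy)-3-[(4S,5S)-4-(4-benzyloxy-3-methoxyphenyl)-2,2-dimethyl-1,3-dioxan-5-yl]-5-methoxybenzaldehyde | COc1cc([C@@H](OC(C)(C)OC2)[C@H]2c2cc(C=O)cc(OC)c2OCc2ccccc2)ccc1OCc1ccccc1 | intermediate
19 | ArB–CH2OH, {4-(benzyloxy)-3-[(4S,5S)-4-(4-benzyloxy-3-methoxyphenyl)-2,2-dimethyl-1,3-dioxan-5-yl]-5-methoxyphenyl}methanol | COc1cc([C@@H](OC(C)(C)OC2)[C@H]2c2cc(CO)cc(OC)c2OCc2ccccc2)ccc1OCc1ccccc1 | intermediate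
20 | ArB–CH2Br, (4S,5S)-5-[2-(benzyloxy)-5-(bromomethyl)-3-methoxyphenyl]-4-[4-(benzyloxy)-3-methoxyphenyl]-2,2-dimethyl-1,3-dioxane | COc1cc([C@@H](OC(C)(C)OC2)[C@H]2c2cc(CBr)cc(OC)c2OCc2ccccc2)ccc1OCc1ccccc1 | intermediate
21 | 2-(allyloxy)-5-bromo-3-methoxybenzaldehyde | COc1cc(Br)cc(C=O)c1OCC=C | intermediate
22 | 2-[2-(allyloxy)-5-bromo-3-methoxyphenyl]acetonitrile | COc1cc(Br)cc(CC#N)c1OCC=C | intermediate
23 | 2-[2-(allyloxy)-5-bromo-3-methoxyphenyl]acetic acid | COc1cc(Br)cc(CC(=O)O)c1OCC=C | intermediate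
24 | (R)-4-benzyl-2-oxazolidinone | O=C1OC[C@@H](Cc2ccccc2)N1 | starting material
25 | mixed anhydride of 23 with pivalic acid | COc1cc(Br)cc(CC(=O)OC(=O)C(C)(C)C)c1OCC=C | intermediate
26 | (R)-4-benzyl-3-{2-[2-(allyloxy)-5-bromo-3-methoxyphenyl]acetyl}oxazolidin-2-one | COc1cc(Br)cc(CC(=O)N2[C@H](Cc3ccccc3)COC2=O)c1OCC=C | intermediate
27 | (R)-4-benzyl-3-{(2S,3R)-2-[2-(allyloxy)-5-bromo-3-methoxyphenyl]-3-[4-(benzyloxy)-3-methoxyphenyl]-3-(trimethylsilyloxy)propanoyl}oxazolidin-2-one | COc1cc(ccc1OCc1ccccc1)[C@H](O[Si](C)(C)C)[C@@H](C(=O)N1[C@H](Cc2ccccc2)COC1=O)c1cc(Br)cc(OC)c1OCC=C | intermediate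
28 | (2R,3R)-2-[2-(allyloxy)-5-bromo-3-methoxyphenyl]-3-[4-(benzyloxy)-3-methoxyphenyl]-3-(trimethylsilyloxy)propan-1-ol | COc1cc(ccc1OCc1ccccc1)[C@H](O[Si](C)(C)C)[C@@H](CO)c1cc(Br)cc(OC)c1OCC=C | intermediate
29 | (1R,2R)-2-[2-(allyloxy)-5-bromo-3-methoxyphenyl]-1-[4-(benzyloxy)-3-methoxyphenyl]propane-1,3-diol | COc1cc(ccc1OCc1ccccc1)[C@H](O)[C@@H](CO)c1cc(Br)cc(OC)c1OCC=C | intermediate
30 | (1R,2R)-2-[2-(allyloxy)-5-bromo-3-methoxyphenyl]-1-[4-(benzyloxy)-3-methoxyphenyl]-3-(tert-butyldimethylsilyloxy)propan-1-ol | COc1cc(ccc1OCc1ccccc1)[C@H](O)[C@@H](CO[Si](C)(C)C(C)(C)C)c1cc(Br)cc(OC)c1OCC=C | intermediate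
31 | (1R,2R)-2-(5-bromo-2-hydroxy-3-methoxyphenyl)-1-[4-(benzyloxy)-3-methoxyphenyl]-3-(tert-butyldimethylsilyloxy)propan-1-ol | COc1cc(ccc1OCc1ccccc1)[C@H](O)[C@@H](CO[Si](C)(C)C(C)(C)C)c1cc(Br)cc(OC)c1O | intermediate
32 | ArA–Br, (2S,3R)-2-[4-(benzyloxy)-3-methoxyphenyl]-5-bromo-3-[(tert-butyldimethylsilyloxy)methyl]-7-methoxy-2,3-dihydrobenzofuran | Brc1cc(OC)c2c(c1)[C@H](CO[Si](C)(C)C(C)(C)C)[C@@H](c1ccc(OCc3ccccc3)c(OC)c1)O2 | intermediate
33 | ArA–Li, aryllithium from 32 | [Li]c1cc(OC)c2c(c1)[C@H](CO[Si](C)(C)C(C)(C)C)[C@@H](c1ccc(OCc3ccccc3)c(OC)c1)O2 | intermediate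
34 | ArA–CHO, (2S,3R)-2-[4-(benzyloxy)-3-methoxyphenyl]-3-[(tert-butyldimethylsilyloxy)methyl]-7-methoxy-2,3-dihydrobenzofuran-5-carbaldehyde | O=Cc1cc(OC)c2c(c1)[C@H](CO[Si](C)(C)C(C)(C)C)[C@@H](c1ccc(OCc3ccccc3)c(OC)c1)O2 | intermediate
35 | 2-ArA-1,3-dithiane | C1CSC(SC1)c1cc(OC)c2c(c1)[C@H](CO[Si](C)(C)C(C)(C)C)[C@@H](c1ccc(OCc3ccccc3)c(OC)c1)O2 | intermediate
36 | 2-lithio-2-ArA-1,3-dithiane | [Li]C1(SCCCS1)c1cc(OC)c2c(c1)[C@H](CO[Si](C)(C)C(C)(C)C)[C@@H](c1ccc(OCc3ccccc3)c(OC)c1)O2 | intermediate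
37 | lithium (4R,5R)-4-(2-ArA-1,3-dithian-2-yl)-5-(l-menthyloxy)-4,5-dihydrofuran-2-olate | [Li]OC1=C[C@@H](C2(SCCCS2)c2cc(OC)c3c(c2)[C@H](CO[Si](C)(C)C(C)(C)C)[C@@H](c2ccc(OCc4ccccc4)c(OC)c2)O3)[C@H](O[C@@H]2C[C@H](C)CC[C@H]2C(C)C)O1 | intermediate
38 | (3R,4R,5R)-3-(ArB-methyl)-4-(2-ArA-1,3-dithian-2-yl)-5-(l-menthyloxy)dihydrofuran-2(3H)-one | COc1cc([C@@H](OC(C)(C)OC2)[C@H]2c2cc(C[C@H]3C(=O)O[C@@H](O[C@@H]7C[C@H](C)CC[C@H]7C(C)C)[C@@H]3C6(SCCCS6)c3cc(OC)c4c(c3)[C@H](CO[Si](C)(C)C(C)(C)C)[C@@H](c3ccc(OCc5ccccc5)c(OC)c3)O4)cc(OC)c2OCc2ccccc2)ccc1OCc1ccccc1 | intermediate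
39 | (3R,4R,5R)-3-(ArB-methyl)-4-(ArA-methyl)-5-(l-menthyloxy)dihydrofuran-2(3H)-one | COc1cc([C@@H](OC(C)(C)OC2)[C@H]2c2cc(C[C@H]3C(=O)O[C@@H](O[C@@H]7C[C@H](C)CC[C@H]7C(C)C)[C@@H]3Cc3cc(OC)c4c(c3)[C@H](CO[Si](C)(C)C(C)(C)C)[C@@H](c3ccc(OCc5ccccc5)c(OC)c3)O4)cc(OC)c2OCc2ccccc2)ccc1OCc1ccccc1 | intermediate
40 | potassium (2R,3R)-2-(ArB-methyl)-3-(ArA-methyl)-4-hydroxybutanoate | COc1cc([C@@H](OC(C)(C)OC2)[C@H]2c2cc(C[C@@H](C(=O)[O-])[C@H](CO)Cc3cc(OC)c4c(c3)[C@H](CO[Si](C)(C)C(C)(C)C)[C@@H](c3ccc(OCc5ccccc5)c(OC)c3)O4)cc(OC)c2OCc2ccccc2)ccc1OCc1ccccc1.[K+] | intermediate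
41 | (3R,4R)-3-(ArB-methyl)-4-(ArA-methyl)dihydrofuran-2(3H)-one | COc1cc([C@@H](OC(C)(C)OC2)[C@H]2c2cc(C[C@H]3C(=O)OC[C@@H]3Cc3cc(OC)c4c(c3)[C@H](CO[Si](C)(C)C(C)(C)C)[C@@H](c3ccc(OCc5ccccc5)c(OC)c3)O4)cc(OC)c2OCc2ccccc2)ccc1OCc1ccccc1 | intermediate
42 | tri-O-benzyl ether of the target (phenols benzylated; diol, hydroxymethyl and lactone free) | COc1cc([C@@H](O)[C@H](CO)c2cc(C[C@H]3C(=O)OC[C@@H]3Cc3cc(OC)c4c(c3)[C@H](CO)[C@@H](c3ccc(OCc5ccccc5)c(OC)c3)O4)cc(OC)c2OCc2ccccc2)ccc1OCc1ccccc1 | intermediate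
43 | CNP0186558.2, (3R,4R)-3-{4-hydroxy-3-[(1S,2S)-1,3-dihydroxy-1-(4-hydroxy-3-methoxyphenyl)propan-2-yl]-5-methoxybenzyl}-4-{[(2S,3R)-2-(4-hydroxy-3-methoxyphenyl)-3-(hydroxymethyl)-7-methoxy-2,3-dihydrobenzofuran-5-yl]methyl}dihydrofuran-2(3H)-one | COc1cc([C@@H](O)[C@H](CO)c2cc(C[C@H]3C(=O)OC[C@@H]3Cc3cc(OC)c4c(c3)[C@H](CO)[C@@H](c3ccc(O)c(OC)c3)O4)cc(OC)c2O)ccc1O | target

**Step count and risks**

Total step count: 27. Longest linear sequence: 16 steps (steps 12–27, from 5 through 35 and 38 to 43).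

Steps most likely to fail:

1. Step 23. The hindered enolate 37 may be benzylated too slowly, so that it is protonated on work-up or exchanges protons with product, and any lithiated dithiane left over when the bromide is added would be benzylated directly. The fallback sets out from 35 and 4 and returns at 38. Only the conjugate addition is run (n-BuLi; 4, −78 °C; aqueous NH4Cl), and the protonated adduct (4R,5R)-4-(2-ArA-1,3-dithian-2-yl)-5-(l-menthyloxy)dihydrofuran-2(3H)-one F1 is isolated and purified. In a separate operation F1 is deprotonated with LiN(i-Pr)2 (THF, −78 °C) to regenerate enolate 37 free of residual carbanion, and 37 is alkylated with 20 in the presence of DMPU, anti to the dithianyl group, to give 38.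

2. Step 16 (step 7 is the same reaction in the enantiomeric series and shares the risk). With the more acidic arylacetyl imide the soft enolisation may lead to O-silylation of the enolate, to retro-aldol equilibration before silylation, or to poor anti or facial selectivity. The fallback sets out from acid 23, auxiliary 9 and aldehyde 12 and returns at 32.
   - Acid 23 is attached to 9 as in step 15 (through anhydride 25) to give (S)-4-benzyl-3-{2-[2-(allyloxy)-5-bromo-3-methoxyphenyl]acetyl}oxazolidin-2-one F2.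
   - The dibutylboron Z-enolate of F2 (Bu2BOTf, i-Pr2NEt, CH2Cl2, −78 → 0 °C; 12; H2O2 work-up) should give, through the closed chair transition state, the syn-aldol (S)-4-benzyl-3-{(2S,3S)-2-[2-(allyloxy)-5-bromo-3-methoxyphenyl]-3-[4-(benzyloxy)-3-methoxyphenyl]-3-hydroxypropanoyl}oxazolidin-2-one F3. Its C2 configuration is the one needed for C3 of the benzofuran.
   - LiBH4 reduction gives (1S,2R)-2-[2-(allyloxy)-5-bromo-3-methoxyphenyl]-1-[4-(benzyloxy)-3-methoxyphenyl]propane-1,3-diol F4.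
   - Deallylation as in step 19 gives (1S,2R)-2-(5-bromo-2-hydroxy-3-methoxyphenyl)-1-[4-(benzyloxy)-3-methoxyphenyl]propane-1,3-diol F5.
   - Catalytic p-toluenesulfonic acid monohydrate in CH2Cl2 ionises the 4-benzyloxybenzylic alcohol, and the phenol captures the cation (5-exo) trans to the hydroxymethyl group, so the carbinol configuration no longer matters. This gives [(2S,3R)-2-(4-benzyloxy-3-methoxyphenyl)-5-bromo-7-methoxy-2,3-dihydrobenzofuran-3-yl]methanol F6.
   - Silylation as in step 18 returns to 32.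

3. Step 24. Nickel boride may desulfurise the hindered dithiane incompletely, or may over-reduce by cleaving benzyl ethers or the benzylic C–O bonds of the dioxane and the dihydrobenzofuran. The fallback sets out from 38 and returns at 39. It replaces the metal-surface reduction by a radical chain: Bu3SnH (excess) and azobisisobutyronitrile in toluene at 110 °C cleave the two C–S bonds in turn through the benzylic α-thio radical and then the benzylic radical. These conditions leave benzyl ethers, acetals and silyl ethers alone. This fallback makes no new compound (F0).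

**Further compounds**

F1 | step 23 | (4R,5R)-4-(2-ArA-1,3-dithian-2-yl)-5-(l-menthyloxy)dihydrofuran-2(3H)-one | O=C1C[C@@H](C2(SCCCS2)c2cc(OC)c3c(c2)[C@H](CO[Si](C)(C)C(C)(C)C)[C@@H](c2ccc(OCc4ccccc4)c(OC)c2)O3)[C@H](O[C@@H]2C[C@H](C)CC[C@H]2C(C)C)O1
F2 | step 16 | (S)-4-benzyl-3-{2-[2-(allyloxy)-5-bromo-3-methoxyphenyl]acetyl}oxazolidin-2-one | COc1cc(Br)cc(CC(=O)N2[C@@H](Cc3ccccc3)COC2=O)c1OCC=C
F3 | step 16 | (S)-4-benzyl-3-{(2S,3S)-2-[2-(allyloxy)-5-bromo-3-methoxyphenyl]-3-[4-(benzyloxy)-3-methoxyphenyl]-3-hydroxypropanoyl}oxazolidin-2-one | COc1cc(ccc1OCc1ccccc1)[C@@H](O)[C@@H](C(=O)N1[C@@H](Cc2ccccc2)COC1=O)c1cc(Br)cc(OC)c1OCC=C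
F4 | step 16 | (1S,2R)-2-[2-(allyloxy)-5-bromo-3-methoxyphenyl]-1-[4-(benzyloxy)-3-methoxyphenyl]propane-1,3-diol | COc1cc(ccc1OCc1ccccc1)[C@@H](O)[C@@H](CO)c1cc(Br)cc(OC)c1OCC=C
F5 | step 16 | (1S,2R)-2-(5-bromo-2-hydroxy-3-methoxyphenyl)-1-[4-(benzyloxy)-3-methoxyphenyl]propane-1,3-diol | COc1cc(ccc1OCc1ccccc1)[C@@H](O)[C@@H](CO)c1cc(Br)cc(OC)c1O
F6 | step 16 | [(2S,3R)-2-(4-benzyloxy-3-methoxyphenyl)-5-bromo-7-methoxy-2,3-dihydrobenzofuran-3-yl]methanol | Brc1cc(OC)c2c(c1)[C@H](CO)[C@@H](c1ccc(OCc3ccccc3)c(OC)c1)O2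
F0 | step 24 | none | none
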